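## Structural features

The target is a sesquilignan in which a 2-aryl-3-(hydroxymethyl)-7-methoxy-2,3-dihydrobenzofuran (DHB) carries, at DHB-C5, a tetrahydrofuran (THF: O1, C2 bonded to the DHB, C3 with CH2OH, C4 with OH and a 4-hydroxy-3-methoxybenzyl group, C5 a methylene). There are five stereocentres in two separate sets. THF-C2, C3 and C4 are contiguous (2R,3R,4S in this numbering), with aryl, CH2OH and benzyl on one face and the tertiary hydroxyl on the other. DHB-C2 and DHB-C3 (2R,3R) carry aryl and CH2OH cis. Both benzylic C–O bonds (THF-C2–O1, para to the DHB oxygen; DHB-C2–O1, para to a phenol) ionise in acid, open through quinone methides in base once the phenols are free, and can be hydrogenolysed; the cis dihydrobenzofuran is also the less stable epimer. The real difficulty is the fully substituted carbinol THF-C4 next to C3 with three carbon substituents crowded on one ring face, together with the kinetic cis-DHB, with no stereochemical relay between the two sets. The key step exploits the THF-C3/C4 pair: H and CH2OH on C3 and OH and benzyl on C4, with CH2OH and OH trans, are what anti opening at C3 of a C3–C4 epoxide gives. That epoxide comes from the C3=C4 alkene of a 2-aryl-4-benzyl-2,5-dihydrofuran, and this alkene is the bond a ring-closing metathesis forms, with THF-C2 as the only stereocentre needed beforehand.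

## Logic of the disconnections

25 ⇒ 24 ⇒ 23. The two phenolic O–benzyl bonds and the primary O–Si bond are cut last. Benzyl survives every basic, organometallic and oxidative step; the silyl group is removed first so that no phenoxide is ever exposed to fluoride. The demand is that hydrogenolysis cleaves the aryl benzyl ethers faster than the two ring benzylic C–O bonds.

23 ⇒ 21 (through 22). The exocyclic C–C bond at THF-C3 is cut and the C4 hydroxyl is read as the oxygen of an epoxide. One carbon and two stereocentres collapse into a single epoxide. The forward step must attack C3 (the only SN2-capable epoxide carbon) with a hydroxymethyl anion equivalent from the face syn to the C2 aryl, without Lewis-acid opening at C4.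

21 ⇒ 20. The two epoxide C–O bonds are cut. Two stereocentres become one trisubstituted alkene whose faces are distinguished only by the C2 aryl; the forward step needs oxygen delivery anti to that aryl.

20 ⇒ 19 (key). The C3=C4 bond is cut. The ring opens to an acyclic bis-allylic ether with a single stereocentre in this domain. The forward step must close a five-membered ring onto a 1,1-disubstituted alkene and leave the new double bond where it forms.

19 ⇒ 13 + 18. The O1–C5 ether bond is cut, giving two fragments of similar size. The forward etherification must use the carbinol oxygen as the nucleophile so that the C2 configuration is retained, under non-acidic conditions.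

13 ⇒ 12 ⇒ 11 ⇒ 10. The carbinol C–H bond (ketone reduction) and then the C2–vinyl bond (carbonyl addition) are cut. This is the one stereocentre of the THF domain that has to come from a reagent, because the DHB stereocentres are too remote to help. The reduction must discriminate aryl from vinyl and must not touch the terminal alkene.

18 ⇒ 16 + 17 ⇒ 15 ⇒ 14. The aryl–CH2 bond is cut to an aryl Grignard reagent and a symmetric bis-allylic dichloride, then the O–benzyl bond. Monosubstitution must be enforced by stoichiometry.

10 ⇒ 9 ⇒ 8 ⇒ 7. Functional-group changes only: O–Si, acetal to aldehyde, ester to primary alcohol. The ester must be reduced before any basic step because DHB-C3–H is acidic while the ester is present.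

7 ⇒ 6. The DHB-C2–C3 bond is cut. Ring and both DHB stereocentres arise in one step from an achiral diazo ester; cis and absolute selectivity must both come from the catalyst.

6 ⇒ 5 ⇒ 4. The diazo nitrogen is removed, then the aryl–CH2 bond at the iodide-bearing carbon is cut. The forward arylation must tolerate an ortho alkoxy group, an acetal and benzyl ethers.

4 ⇒ 3 ⇒ 1 + 2. The acetal is returned to the aldehyde and the aryl O–CH2 bond is cut to a hindered, acidic phenol and a primary benzylic alcohol.

## Other disconnections considered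

Alternative 1: The cut is again DHB-C2–C3, but made at the end, on a substrate that already holds the complete silylated tetrahydrofuran. Diazo ester A1 would lose N2 on Rh2(S-PTTL)4 and the carbenoid would insert into the neighbouring ArCH2–O C–H bond to give cis ester A2; ester reduction and removal of four silyl groups would follow.
- In favour: the insertion is the same reaction as step 5 of the chosen plan, so on mechanism the two are equal. The alternative is better in that the epimerisable cis ring is made last and never meets Grignard reagents, NaH or peracid.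
- Against: the step whose cis and enantioselectivity rest entirely on the catalyst is run on the most advanced intermediate. A1 offers the carbenoid additional Lewis-basic sites (the ring ether and four silyl ethers). The arylacetate needed for the diazo group has acidic protons that clash with the organometallic steps building the tetrahydrofuran, so it must be installed late next to a hindered aryl ether or protected. The final fluoride treatment generates phenoxides para to both benzylic ethers.
- Step economy: no gain. The tetrahydrofuran still has to be built, so the order changes but not the length; the estimate is equal or one to two steps longer.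

Alternative 2: The cut is the aryl C7a–O1 bond. The benzylic alkoxide of bromo alcohol A3 would couple with the ortho C–Br bond (CuI, 3,4,7,8-tetramethyl-1,10-phenanthroline, Cs2CO3, hot toluene) to give A4. The bond forms at an sp2 carbon, so neither stereocentre is touched.
- In favour: the cis relationship is fixed in an acyclic precursor, where it can be set by acyclic stereocontrol and checked before closure. On stereochemical security of the cis ring this is better than a catalyst-controlled insertion. No diazo compound or chiral rhodium catalyst is needed.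
- Against: A4 carries no substituent at DHB-C5. The carbon would have to be introduced afterwards by electrophilic substitution with three competing positions (C5, C4, C6), unless a masked formyl group is carried through the coupling. The tosylate must later be removed under conditions that threaten the cis ring once a phenoxide is para to DHB-C2. The bromide is flanked by two ortho substituents, and the acyclic precursor needs its own enantio- and diastereoselective assembly.
- Step economy: estimated three to five steps longer to reach the stage of 10, and weaker on regiochemistry.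

Alternative 3: The cut is DHB-C3–C3a. Bromine–lithium exchange on threo epoxy ether A5 (n-BuLi, THF, −78 °C) would give an aryllithium that attacks the inner epoxide carbon in a 5-exo mode with inversion, giving A6, which is identical with 8.
- In favour: the closure is stereospecific, so cis follows from threo without any cis/trans selectivity. The absolute configuration would come from asymmetric epoxidation chemistry. The hydroxymethyl group appears at the right oxidation level with no epimerisable ester. On these three points it is better than steps 5 and 6. Because A6 is 8, it would join the chosen route directly, with about equal step count.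
- Against: A5 requires an aryl ether bond at a secondary p-alkoxybenzylic carbon with clean inversion, using a phenol flanked by Br and OMe; SN1 leakage would erode the threo purity. A kinetic resolution on the way costs half the material. The basic organolithium can deprotonate the ArO–CH position and open the epoxide by elimination, or close 6-endo to a chroman-3-ol.
- Overall: the stereochemical logic is stronger and the precursor is weaker, so it is kept in mind as a replacement for steps 1–5 rather than adopted.

Key step: step 14

Assumption 1: Rh2(S-PTTL)4 is taken to give the (2R,3S) cis ester 7, by analogy with simpler 2-(benzyloxy)aryl diazoacetates; if the sense is opposite, Rh2(R-PTTL)4 is used and nothing else changes.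
Assumption 2: in the oxazaborolidine reduction of 12 the dihydrobenzofuranyl group acts as the large substituent and vinyl as the small one.
Abbreviation: DBF* = the (2R,3R)-2-[4-(benzyloxy)-3-methoxyphenyl]-3-{[(tert-butyldimethylsilyl)oxy]methyl}-7-methoxy-2,3-dihydro-1-benzofuran-5-yl group.

## Route

Step 1
Reactants: 1 5-iodovanillin (4-hydroxy-3-iodo-5-methoxybenzaldehyde); 2 [4-(benzyloxy)-3-methoxyphenyl]methanol
Product: 3 4-{[4-(benzyloxy)-3-methoxyphenyl]methoxy}-3-iodo-5-methoxybenzaldehyde
Conditions: PPh3, DIAD, THF, 0 °C → rt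
Reagents that add atoms: none
Why: Mitsunobu etherification; the phenol, acidified by the iodo and formyl groups, is a good pronucleophile and displaces the primary benzylic alkoxyphosphonium by SN2, which avoids isolating a labile p-alkoxybenzyl halide.

Step 2
Reactants: 3 aryl ether aldehyde
Product: 4 2-{[4-(benzyloxy)-3-methoxyphenyl]methoxy}-5-(dimethoxymethyl)-1-iodo-3-methoxybenzene
Conditions: HC(OMe)3, MeOH, PPTS (cat.), rt; Et3N quench
Reagents that add atoms: trimethyl orthoformate, COC(OC)OC; methanol, CO
Why: Acid-catalysed acetalisation driven by the orthoformate; it masks the aldehyde against the zinc enolate, the amidine base, the carbenoid and the hydride of steps 3–6, and PPTS is mild enough for the p-alkoxybenzyl aryl ether.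

Step 3
Reactants: 4 iodo acetal
Product: 5 methyl 2-[2-{[4-(benzyloxy)-3-methoxyphenyl]methoxy}-5-(dimethoxymethyl)-3-methoxyphenyl]acetate
Conditions: BrZnCH2CO2Me (from BrCH2CO2Me and Zn), Pd2(dba)3 (cat.), XPhos, THF, 60 °C
Reagents that add atoms: bromo(2-methoxy-2-oxoethyl)zinc, COC(=O)C[Zn]Br
Why: Palladium-catalysed α-arylation of an ester zinc enolate (Reformatsky reagent in a Negishi-type coupling): oxidative addition of the aryl iodide to zerovalent palladium, transmetalation and reductive elimination; the neutral zinc enolate leaves acetal and benzyl ethers alone and the bulky biarylphosphine copes with the ortho alkoxy group.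

Step 4
Reactants: 5 methyl arylacetate
Product: 6 methyl 2-[2-{[4-(benzyloxy)-3-methoxyphenyl]methoxy}-5-(dimethoxymethyl)-3-methoxyphenyl]-2-diazoacetate
Conditions: p-ABSA, DBU, MeCN, 0 °C → rt
Reagents that add atoms: 4-acetamidobenzenesulfonyl azide (p-ABSA), CC(=O)Nc1ccc(cc1)S(=O)(=O)N=[N+]=[N-]
Why: Regitz diazo transfer; the benzylic ester C–H is acidic enough for DBU and the enolate attacks the terminal azide nitrogen, giving the aryl diazoacetate and the sulfonamide.

Step 5
Reactants: 6 aryl diazoacetate
Product: 7 methyl (2R,3S)-2-[4-(benzyloxy)-3-methoxyphenyl]-5-(dimethoxymethyl)-7-methoxy-2,3-dihydro-1-benzofuran-3-carboxylate (cis)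
Conditions: Rh2(S-PTTL)4 (1 mol %), toluene, −60 °C
Reagents that add atoms: none
Why: Intramolecular 1,5 C–H insertion of a donor/acceptor rhodium carbenoid into the ArCH2–O bond, which is activated by oxygen and by the electron-rich aryl group; this is the known cis-selective route to 2-aryl-2,3-dihydrobenzofuran-3-carboxylates. The chiral carboxylate ligands set DHB-C2 and DHB-C3 together (cis, 2R,3S), and the low temperature suppresses ylide pathways and C3 epimerisation.

Step 6
Reactants: 7 cis ester
Product: 9 (2R,3R)-2-[4-(benzyloxy)-3-methoxyphenyl]-3-(hydroxymethyl)-7-methoxy-2,3-dihydro-1-benzofuran-5-carbaldehyde, via hydroxy acetal 8 (not isolated)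
Conditions: i-Bu2AlH (3 equiv), CH2Cl2, −78 → −30 °C; aq. potassium sodium tartrate; then aq. oxalic acid, THF, rt
Reagents that add atoms: water, O
Why: Non-basic hydride reduction of the ester removes the acidic DHB-C3–H problem without epimerisation; the dimethyl acetal of an electron-rich benzaldehyde then hydrolyses in dilute acid far faster than the benzylic ether ionises. The descriptor at C3 changes from S to R only because the substituent priority changes.

Step 7
Reactants: 9 hydroxy aldehyde
Product: 10 (2R,3R)-2-[4-(benzyloxy)-3-methoxyphenyl]-3-{[(tert-butyldimethylsilyl)oxy]methyl}-7-methoxy-2,3-dihydro-1-benzofuran-5-carbaldehyde (DBF*-carbaldehyde)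
Conditions: TBSCl, imidazole, CH2Cl2, 0 °C → rt
Reagents that add atoms: tert-butyldimethylsilyl chloride, CC(C)(C)[Si](C)(C)Cl
Why: Standard silylation of a primary alcohol; the silyl ether withstands the Grignard, hydride, peracid and peroxide steps and leaves with fluoride at the end.

Step 8
Reactants: 10 DBF*-carbaldehyde
Product: 11 1-(DBF*)prop-2-en-1-ol (both epimers at the carbinol carbon)
Conditions: CH2=CHMgBr, THF, −78 °C; aq. NH4Cl
Reagents that add atoms: vinylmagnesium bromide, C=C[Mg]Br
Why: Grignard addition to an aryl aldehyde; the new centre forms without control and is erased in step 9.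

Step 9
Reactants: 11 allylic alcohol epimers
Product: 12 1-(DBF*)prop-2-en-1-one
Conditions: MnO2 (activated, excess), CH2Cl2, rt
Reagents that add atoms: none
Why: MnO2 oxidises the benzylic, allylic alcohol selectively under neutral conditions; the aryl vinyl ketone is filtered and used at once to avoid polymerisation.

Step 10
Reactants: 12 aryl vinyl ketone
Product: 13 (1R)-1-(DBF*)prop-2-en-1-ol
Conditions: (S)-2-methyl-CBS-oxazaborolidine (0.3 equiv), catecholborane, toluene, −78 °C
Reagents that add atoms: none
Why: Corey–Bakshi–Shibata reduction; the ketone binds the ring boron anti to the larger aryl group and hydride is delivered from the nitrogen-bound borane to one face, giving the R carbinol under reagent control. Catecholborane at −78 °C spares the vinyl group from hydroboration.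

Step 11
Reactants: 14 4-bromo-2-methoxyphenol
Product: 15 1-(benzyloxy)-4-bromo-2-methoxybenzene
Conditions: BnBr, K2CO3, acetone, reflux
Reagents that add atoms: benzyl bromide, BrCc1ccccc1
Why: Williamson etherification of a phenoxide with a benzylic bromide.

Step 12
Reactants: 15 aryl bromide; 16 3-chloro-2-(chloromethyl)prop-1-ene
Product: 18 1-(benzyloxy)-4-[2-(chloromethyl)prop-2-en-1-yl]-2-methoxybenzene, via aryl Grignard reagent 17 (not isolated)
Conditions: Mg, THF, 50 °C; then added slowly to 16 (3 equiv), CuI (5 mol %), THF, −10 °C → rt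
Reagents that add atoms: none
Why: Copper-catalysed allylic substitution of a Grignard reagent; on the symmetric dichloride the SN2 and SN2' paths give the same product, and the excess of dichloride, removed afterwards by distillation, limits double substitution.

Step 13
Reactants: 13 (R)-allylic alcohol; 18 allylic chloride
Product: 19 (1R)-1-(DBF*)prop-2-en-1-yl 2-[4-(benzyloxy)-3-methoxybenzyl]prop-2-en-1-yl ether
Conditions: NaH, Bu4NI (cat.), THF/DMF, 0 °C → rt
Reagents that add atoms: none
Why: Williamson etherification with in situ iodide exchange; the carbinol oxygen is the nucleophile, so its C–O bond is not broken and the R configuration is retained, and no acid is present to ionise the p-alkoxybenzylic allylic centre.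

Step 14
Reactants: 19 diene
Product: 20 (2R)-4-[4-(benzyloxy)-3-methoxybenzyl]-2-(DBF*)-2,5-dihydrofuran
Conditions: second-generation Grubbs catalyst RuCl2(=CHPh)(H2IMes)(PCy3) (5 mol %), 1,4-benzoquinone (10 mol %), CH2Cl2 (0.01 M), 40 °C
Reagents that add atoms: none
Why: Olefin metathesis through metallacyclobutanes: the ruthenium benzylidene first engages the unhindered vinyl group (cycloaddition, cycloreversion, loss of styrene) to place an alkylidene on the carbon that becomes C3, which then adds across the 1,1-disubstituted alkene; collapse of the second ruthenacyclobutane forms C3=C4 and returns Ru=CH2, and loss of ethylene makes the sequence irreversible. The closest known reaction type is ring-closing metathesis of allyl 2-substituted-allyl ethers to 3-substituted 2,5-dihydrofurans with N-heterocyclic-carbene ruthenium catalysts. The ring closed is the five-membered oxacycle O1–C2–C3–C4–C5, by intramolecular alkylidene transfer with the new double bond endocyclic; the gem-disubstituted alkene cannot homodimerise, so cyclisation is its only productive path. No stereocentre is created, and C2 is a spectator whose C–H and C–O bonds are untouched, so the R configuration from step 10 is carried through. The step needs chemoselectivity for closure over intermolecular metathesis, which dilution and the 1,6-relationship of the alkenes secure, and positional integrity of the new alkene, which benzoquinone secures by intercepting ruthenium hydrides. Benzyl ethers, the silyl ether and the acid-sensitive benzylic ether are inert to the neutral catalyst.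

Step 15
Reactants: 20 dihydrofuran
Product: 21 (1R,4S,5S)-1-[4-(benzyloxy)-3-methoxybenzyl]-4-(DBF*)-3,6-dioxabicyclo[3.1.0]hexane (epoxide oxygen anti to DBF*)
Conditions: m-CPBA, NaHCO3, CH2Cl2, 0 °C
Reagents that add atoms: m-chloroperoxybenzoic acid, OOC(=O)c1cccc(Cl)c1
Why: Prilezhaev epoxidation; concerted syn transfer of oxygen to the electron-rich trisubstituted alkene from the face opposite the C2 aryl sets C3 and C4 relative to C2 by steric control, and the bicarbonate buffer protects the tertiary epoxide and the benzylic ether from the acid formed.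

Step 16
Reactants: 21 epoxide
Product: 23 (3S,4R,5R)-3-[4-(benzyloxy)-3-methoxybenzyl]-4-(hydroxymethyl)-5-(DBF*)oxolan-3-ol, via hydroxy silane 22 (not isolated)
Conditions: (i-PrO)Me2SiCH2MgCl (4 equiv, from (i-PrO)Me2SiCH2Cl and Mg), CuI (20 mol %), THF, −20 → 0 °C; aq. NH4Cl; then KF, KHCO3, 30% H2O2, THF/MeOH, rt
Reagents that add atoms: (isopropoxydimethylsilyl)methylmagnesium chloride, CC(C)O[Si](C)(C)C[Mg]Cl; hydrogen peroxide, OO
Why: Copper-catalysed Grignard opening of an epoxide by SN2 at THF-C3 (C4 is fully substituted), with inversion: the carbon enters on the aryl face, so CH2 ends cis to the aryl while the C4 oxygen keeps its place trans to it. Tamao oxidation then converts the C–Si bond to C–OH; the silylmethyl Grignard reagent is the established hydroxymethyl anion equivalent for epoxides.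

Step 17
Reactants: 23 silyl-protected diol
Product: 24 (3S,4R,5R)-3-[4-(benzyloxy)-3-methoxybenzyl]-5-[(2R,3R)-2-[4-(benzyloxy)-3-methoxyphenyl]-3-(hydroxymethyl)-7-methoxy-2,3-dihydro-1-benzofuran-5-yl]-4-(hydroxymethyl)oxolan-3-ol
Conditions: Bu4NF, THF, 0 °C → rt
Reagents that add atoms: none
Why: Fluoride desilylation of a primary silyl ether; it is done while both phenols are still benzylated, so no phenoxide para to a benzylic ether can form under the basic fluoride.

Step 18
Reactants: 24 bis-benzyl ether
Product: 25 (3S,4R,5R)-3-(4-hydroxy-3-methoxybenzyl)-5-[(2R,3R)-2-(4-hydroxy-3-methoxyphenyl)-3-(hydroxymethyl)-7-methoxy-2,3-dihydro-1-benzofuran-5-yl]-4-(hydroxymethyl)oxolan-3-ol (CNP0284796.1)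
Conditions: H2 (1 atm), 10% Pd/C, EtOAc/MeOH, rt; stopped when 24 is consumed
Reagents that add atoms: none
Why: Hydrogenolysis of aryl benzyl ethers under neutral conditions; these unhindered O–benzyl groups should cleave faster than the two ring benzylic C–O bonds, and neither acid nor base is present to epimerise the cis ring.

## Compound list

1 | 5-iodovanillin (4-hydroxy-3-iodo-5-methoxybenzaldehyde) | COc1cc(C=O)cc(I)c1O | starting material
2 | [4-(benzyloxy)-3-methoxyphenyl]methanol | COc1cc(CO)ccc1OCc1ccccc1 | starting material
3 | 4-{[4-(benzyloxy)-3-methoxyphenyl]methoxy}-3-iodo-5-methoxybenzaldehyde | COc1cc(C=O)cc(I)c1OCc1ccc(OCc2ccccc2)c(OC)c1 | intermediate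
4 | 2-{[4-(benzyloxy)-3-methoxyphenyl]methoxy}-5-(dimethoxymethyl)-1-iodo-3-methoxybenzene | COC(OC)c1cc(OC)c(OCc2ccc(OCc3ccccc3)c(OC)c2)c(I)c1 | intermediate
5 | methyl 2-[2-{[4-(benzyloxy)-3-methoxyphenyl]methoxy}-5-(dimethoxymethyl)-3-methoxyphenyl]acetate | COC(OC)c1cc(OC)c(OCc2ccc(OCc3ccccc3)c(OC)c2)c(CC(=O)OC)c1 | intermediate
6 | methyl 2-[2-{[4-(benzyloxy)-3-methoxyphenyl]methoxy}-5-(dimethoxymethyl)-3-methoxyphenyl]-2-diazoacetate | COC(OC)c1cc(OC)c(OCc2ccc(OCc3ccccc3)c(OC)c2)c(c1)C(=[N+]=[N-])C(=O)OC | intermediate
7 | methyl (2R,3S)-2-[4-(benzyloxy)-3-methoxyphenyl]-5-(dimethoxymethyl)-7-methoxy-2,3-dihydro-1-benzofuran-3-carboxylate (cis) | COC(OC)c3cc(OC)c4c(c3)[C@H](C(=O)OC)[C@H](c3ccc(OCc5ccccc5)c(OC)c3)O4 | intermediate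
8 | [(2R,3R)-2-[4-(benzyloxy)-3-methoxyphenyl]-5-(dimethoxymethyl)-7-methoxy-2,3-dihydro-1-benzofuran-3-yl]methanol (not isolated) | COC(OC)c3cc(OC)c4c(c3)[C@H](CO)[C@H](c3ccc(OCc5ccccc5)c(OC)c3)O4 | intermediate
9 | (2R,3R)-2-[4-(benzyloxy)-3-methoxyphenyl]-3-(hydroxymethyl)-7-methoxy-2,3-dihydro-1-benzofuran-5-carbaldehyde | O=Cc3cc(OC)c4c(c3)[C@H](CO)[C@H](c3ccc(OCc5ccccc5)c(OC)c3)O4 | intermediate
10 | (2R,3R)-2-[4-(benzyloxy)-3-methoxyphenyl]-3-{[(tert-butyldimethylsilyl)oxy]methyl}-7-methoxy-2,3-dihydro-1-benzofuran-5-carbaldehyde | O=Cc3cc(OC)c4c(c3)[C@H](CO[Si](C)(C)C(C)(C)C)[C@H](c3ccc(OCc5ccccc5)c(OC)c3)O4 | intermediate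
11 | 1-(DBF*)prop-2-en-1-ol, both carbinol epimers | C=CC(O)c3cc(OC)c4c(c3)[C@H](CO[Si](C)(C)C(C)(C)C)[C@H](c3ccc(OCc5ccccc5)c(OC)c3)O4 | intermediate
12 | 1-(DBF*)prop-2-en-1-one | C=CC(=O)c3cc(OC)c4c(c3)[C@H](CO[Si](C)(C)C(C)(C)C)[C@H](c3ccc(OCc5ccccc5)c(OC)c3)O4 | intermediate
13 | (1R)-1-(DBF*)prop-2-en-1-ol | C=C[C@@H](O)c3cc(OC)c4c(c3)[C@H](CO[Si](C)(C)C(C)(C)C)[C@H](c3ccc(OCc5ccccc5)c(OC)c3)O4 | intermediate
14 | 4-bromo-2-methoxyphenol | COc1cc(Br)ccc1O | starting material
15 | 1-(benzyloxy)-4-bromo-2-methoxybenzene | COc1cc(Br)ccc1OCc1ccccc1 | intermediate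
16 | 3-chloro-2-(chloromethyl)prop-1-ene | C=C(CCl)CCl | starting material
17 | [4-(benzyloxy)-3-methoxyphenyl]magnesium bromide (not isolated) | COc1cc([Mg]Br)ccc1OCc1ccccc1 | intermediate
18 | 1-(benzyloxy)-4-[2-(chloromethyl)prop-2-en-1-yl]-2-methoxybenzene | C=C(CCl)Cc1ccc(OCc2ccccc2)c(OC)c1 | intermediate
19 | (1R)-1-(DBF*)prop-2-en-1-yl 2-[4-(benzyloxy)-3-methoxybenzyl]prop-2-en-1-yl ether | C=C[C@@H](OCC(=C)Cc1ccc(OCc2ccccc2)c(OC)c1)c3cc(OC)c4c(c3)[C@H](CO[Si](C)(C)C(C)(C)C)[C@H](c3ccc(OCc5ccccc5)c(OC)c3)O4 | intermediate
20 | (2R)-4-[4-(benzyloxy)-3-methoxybenzyl]-2-(DBF*)-2,5-dihydrofuran | COc1cc(CC2=C[C@H](c3cc(OC)c4c(c3)[C@H](CO[Si](C)(C)C(C)(C)C)[C@H](c3ccc(OCc5ccccc5)c(OC)c3)O4)OC2)ccc1OCc1ccccc1 | intermediate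
21 | (1R,4S,5S)-1-[4-(benzyloxy)-3-methoxybenzyl]-4-(DBF*)-3,6-dioxabicyclo[3.1.0]hexane, epoxide oxygen anti to DBF* | COc1cc(C[C@@]26CO[C@@H](c3cc(OC)c4c(c3)[C@H](CO[Si](C)(C)C(C)(C)C)[C@H](c3ccc(OCc5ccccc5)c(OC)c3)O4)[C@@H]2O6)ccc1OCc1ccccc1 | intermediate
22 | (3S,4R,5R)-3-[4-(benzyloxy)-3-methoxybenzyl]-4-{[dimethyl(propan-2-yloxy)silyl]methyl}-5-(DBF*)oxolan-3-ol (not isolated) | COc1cc(C[C@@]2(O)CO[C@@H](c3cc(OC)c4c(c3)[C@H](CO[Si](C)(C)C(C)(C)C)[C@H](c3ccc(OCc5ccccc5)c(OC)c3)O4)[C@H]2C[Si](C)(C)OC(C)C)ccc1OCc1ccccc1 | intermediate
23 | (3S,4R,5R)-3-[4-(benzyloxy)-3-methoxybenzyl]-4-(hydroxymethyl)-5-(DBF*)oxolan-3-ol | COc1cc(C[C@@]2(O)CO[C@@H](c3cc(OC)c4c(c3)[C@H](CO[Si](C)(C)C(C)(C)C)[C@H](c3ccc(OCc5ccccc5)c(OC)c3)O4)[C@H]2CO)ccc1OCc1ccccc1 | intermediate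
24 | (3S,4R,5R)-3-[4-(benzyloxy)-3-methoxybenzyl]-5-[(2R,3R)-2-[4-(benzyloxy)-3-methoxyphenyl]-3-(hydroxymethyl)-7-methoxy-2,3-dihydro-1-benzofuran-5-yl]-4-(hydroxymethyl)oxolan-3-ol | COc1cc(C[C@@]2(O)CO[C@@H](c3cc(OC)c4c(c3)[C@H](CO)[C@H](c3ccc(OCc5ccccc5)c(OC)c3)O4)[C@H]2CO)ccc1OCc1ccccc1 | intermediate
25 | (3S,4R,5R)-3-(4-hydroxy-3-methoxybenzyl)-5-[(2R,3R)-2-(4-hydroxy-3-methoxyphenyl)-3-(hydroxymethyl)-7-methoxy-2,3-dihydro-1-benzofuran-5-yl]-4-(hydroxymethyl)oxolan-3-ol | COc1cc(C[C@@]2(O)CO[C@@H](c3cc(OC)c4c(c3)[C@H](CO)[C@H](c3ccc(O)c(OC)c3)O4)[C@H]2CO)ccc1O | target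

## Step count and least certain steps

Total step count: 18. Longest linear sequence: 16 steps (steps 1–10, then 13–18, from 1 to 25).

Step 14 (key step). The most likely failure is slow engagement of the gem-disubstituted alkene, which gives decaying catalyst time to form ruthenium hydrides that move the allyl ether or the new ring double bond toward O1 (enol ether, then aromatisation to the furan). The fallback sets out from 13 and comes back at 20, and keeps the arylmethyl group off the alkene during ring closure. The alkoxide of 13 is alkylated with an excess of 16 (NaH, Bu4NI, THF/DMF) to give (1R)-1-(DBF*)prop-2-en-1-yl 2-(chloromethyl)prop-2-en-1-yl ether F1. Ring-closing metathesis of this smaller diene with the same catalyst gives (2R)-4-(chloromethyl)-2-(DBF*)-2,5-dihydrofuran F2. Coupling of F2 with Grignard reagent 17 under Li2CuCl4 catalysis (THF, −30 °C) should substitute at the primary carbon, because the other allylic terminus (C3) is shielded by the aryl-bearing C2, and gives 20.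

Step 16. The most likely failure is that backside approach to C3 on the aryl face, next to a fully substituted carbon, is too slow, so that magnesium halide opens the epoxide at C4 or triggers a hydride shift to a C3 ketone. The fallback sets out from 20 and comes back at 23; it places the crowded substituent by delivering hydrogen, not carbon, to the open face. Upjohn dihydroxylation of 20 (OsO4 cat., N-methylmorpholine N-oxide, acetone/H2O) anti to the aryl gives (3R,4S,5S)-3-[4-(benzyloxy)-3-methoxybenzyl]-5-(DBF*)oxolane-3,4-diol F3. Parikh–Doering oxidation (SO3·pyridine, DMSO, i-Pr2NEt, 0 °C) of the secondary hydroxyl gives (2S,4R)-4-[4-(benzyloxy)-3-methoxybenzyl]-4-hydroxy-2-(DBF*)oxolan-3-one F4. Non-basic methylenation with Cp2Ti(μ-Cl)(μ-CH2)AlMe2 gives 3-[4-(benzyloxy)-3-methoxybenzyl]-4-methylidene-5-(DBF*)oxolan-3-ol F5, with the configuration of 23 at its two ring stereocentres. Hydroboration with 9-BBN from the face opposite both the aryl and the benzyl group, then NaBO3, puts H trans and CH2OH cis to the aryl and gives 23. This is two steps longer, and C2 of F4 is epimerisable, which is why the reagents are non-basic.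

Step 15. The most likely failure is poor facial selectivity, since the C2 aryl is the only differentiating element and sits one atom away from C4. The fallback sets out from 20 and comes back at 21, and replaces substrate control by reagent control: a Shi epoxidation (Oxone, 2KHSO5·KHSO4·K2SO4; K2CO3; Bu4NHSO4; MeCN/dimethoxymethane/aqueous buffer, 0 °C). Trisubstituted alkenes are its best substrates. The ketone enantiomer whose spiro transition state delivers oxygen anti to the aryl is used; on the usual model this is the enantiomer of the fructose-derived ketone, made from L-sorbose, and this assignment is a prediction. The basic medium also suits the acid-sensitive epoxide.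

Step 10. The most likely failure is incomplete discrimination between two sp2 substituents (aryl and vinyl) at the ketone, with conjugate reduction or hydroboration of the enone as side paths. The fallback sets out from 11 and comes back at 13, bypassing 12. The epimer mixture 11 is subjected to a Sharpless kinetic-resolution epoxidation (Ti(Oi-Pr)4, D-(−)-diisopropyl tartrate, t-BuOOH, 4 Å sieves, CH2Cl2, −20 °C). By the usual model this consumes the S carbinol epimer as the erythro epoxy alcohol (R)-(DBF*)[(2S)-oxiran-2-yl]methanol F6 and leaves 13, which is separated by chromatography. The cost is half of the material.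

Step 5. The most likely failure is erosion of cis selectivity, because the ether oxygen is flanked by two ortho substituents and the benzylic C–H bonds are twisted away from the carbenoid, together with C3 epimerisation on handling. The fallback sets out from 7 as obtained, mixed with its C3 epimer methyl (2R,3R)-2-[4-(benzyloxy)-3-methoxyphenyl]-5-(dimethoxymethyl)-7-methoxy-2,3-dihydro-1-benzofuran-3-carboxylate F7, and comes back at 7. The mixture is deprotonated with LiN(i-Pr)2 (THF, −78 °C) to the lithium ester enolate F8, in which the ring C–O bond lies in the nodal plane of the enolate and so resists elimination. Kinetic protonation with a bulky phenol (2,6-di-tert-butyl-4-methylphenol) from the face opposite the C2 aryl returns the ester cis to the aryl. This corrects the diastereomer ratio only; the enantiomeric purity still rests on the catalyst.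

## Further compounds

F1 | step 14 | (1R)-1-(DBF*)prop-2-en-1-yl 2-(chloromethyl)prop-2-en-1-yl ether | C=C[C@@H](OCC(=C)CCl)c3cc(OC)c4c(c3)[C@H](CO[Si](C)(C)C(C)(C)C)[C@H](c3ccc(OCc5ccccc5)c(OC)c3)O4
F2 | step 14 | (2R)-4-(chloromethyl)-2-(DBF*)-2,5-dihydrofuran | ClCC2=C[C@H](c3cc(OC)c4c(c3)[C@H](CO[Si](C)(C)C(C)(C)C)[C@H](c3ccc(OCc5ccccc5)c(OC)c3)O4)OC2
F3 | step 16 | (3R,4S,5S)-3-[4-(benzyloxy)-3-methoxybenzyl]-5-(DBF*)oxolane-3,4-diol, both hydroxyls anti to DBF* | COc1cc(C[C@@]2(O)CO[C@@H](c3cc(OC)c4c(c3)[C@H](CO[Si](C)(C)C(C)(C)C)[C@H](c3ccc(OCc5ccccc5)c(OC)c3)O4)[C@@H]2O)ccc1OCc1ccccc1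
F4 | step 16 | (2S,4R)-4-[4-(benzyloxy)-3-methoxybenzyl]-4-hydroxy-2-(DBF*)oxolan-3-one | COc1cc(C[C@@]2(O)CO[C@@H](c3cc(OC)c4c(c3)[C@H](CO[Si](C)(C)C(C)(C)C)[C@H](c3ccc(OCc5ccccc5)c(OC)c3)O4)C2=O)ccc1OCc1ccccc1
F5 | step 16 | 3-[4-(benzyloxy)-3-methoxybenzyl]-4-methylidene-5-(DBF*)oxolan-3-ol, hydroxyl trans to DBF* | COc1cc(C[C@@]2(O)CO[C@@H](c3cc(OC)c4c(c3)[C@H](CO[Si](C)(C)C(C)(C)C)[C@H](c3ccc(OCc5ccccc5)c(OC)c3)O4)C2=C)ccc1OCc1ccccc1
F0 | step 15 | none | none
F6 | step 10 | (R)-(DBF*)[(2S)-oxiran-2-yl]methanol (erythro) | O[C@H](c3cc(OC)c4c(c3)[C@H](CO[Si](C)(C)C(C)(C)C)[C@H](c3ccc(OCc5ccccc5)c(OC)c3)O4)[C@@H]1CO1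
F7 | step 5 | methyl (2R,3R)-2-[4-(benzyloxy)-3-methoxyphenyl]-5-(dimethoxymethyl)-7-methoxy-2,3-dihydro-1-benzofuran-3-carboxylate (trans) | COC(OC)c3cc(OC)c4c(c3)[C@@H](C(=O)OC)[C@H](c3ccc(OCc5ccccc5)c(OC)c3)O4
F8 | step 5 | lithium enolate of 7 (C2 S) | COC(OC)c3cc(OC)c4c(c3)C(=C([O-])OC)[C@H](c3ccc(OCc5ccccc5)c(OC)c3)O4.[Li+]
A1 | alternative 1 | methyl 2-diazo-2-{2-[(4-{[tert-butyl(dimethyl)silyl]oxy}-3-methoxyphenyl)methoxy]-3-methoxy-5-[(2R,3R,4S)-4-(4-{[tert-butyl(dimethyl)silyl]oxy}-3-methoxybenzyl)-3-({[tert-butyl(dimethyl)silyl]oxy}methyl)-4-[(triethylsilyl)oxy]oxolan-2-yl]phenyl}acetate | COc1cc(C[C@@]2(O[Si](CC)(CC)CC)CO[C@@H](c3cc(OC)c(OCc4ccc(O[Si](C)(C)C(C)(C)C)c(OC)c4)c(c3)C(=[N+]=[N-])C(=O)OC)[C@H]2CO[Si](C)(C)C(C)(C)C)ccc1O[Si](C)(C)C(C)(C)C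
A2 | alternative 1 | methyl (2R,3S)-2-(4-{[tert-butyl(dimethyl)silyl]oxy}-3-methoxyphenyl)-7-methoxy-5-[(2R,3R,4S)-4-(4-{[tert-butyl(dimethyl)silyl]oxy}-3-methoxybenzyl)-3-({[tert-butyl(dimethyl)silyl]oxy}methyl)-4-[(triethylsilyl)oxy]oxolan-2-yl]-2,3-dihydro-1-benzofuran-3-carboxylate | COc1cc(C[C@@]2(O[Si](CC)(CC)CC)CO[C@@H](c3cc(OC)c4c(c3)[C@H](C(=O)OC)[C@H](c3ccc(O[Si](C)(C)C(C)(C)C)c(OC)c3)O4)[C@H]2CO[Si](C)(C)C(C)(C)C)ccc1O[Si](C)(C)C(C)(C)C
A3 | alternative 2 | 4-[(1R,2R)-2-(2-bromo-3-methoxyphenyl)-3-{[tert-butyl(dimethyl)silyl]oxy}-1-hydroxypropyl]-2-methoxyphenyl 4-methylbenzenesulfonate | c1cc(OC)c(Br)c(c1)[C@H](CO[Si](C)(C)C(C)(C)C)[C@H](c1ccc(OS(=O)(=O)c2ccc(C)cc2)c(OC)c1)O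
A4 | alternative 2 | 4-[(2R,3R)-3-({[tert-butyl(dimethyl)silyl]oxy}methyl)-7-methoxy-2,3-dihydro-1-benzofuran-2-yl]-2-methoxyphenyl 4-methylbenzenesulfonate | c3cc(OC)c4c(c3)[C@H](CO[Si](C)(C)C(C)(C)C)[C@H](c5ccc(OS(=O)(=O)c6ccc(C)cc6)c(OC)c5)O4
A5 | alternative 3 | 2-bromo-1-{(S)-[4-(benzyloxy)-3-methoxyphenyl][(2S)-oxiran-2-yl]methoxy}-4-(dimethoxymethyl)-6-methoxybenzene (threo) | COC(OC)c1cc(OC)c(O[C@@H](c2ccc(OCc3ccccc3)c(OC)c2)[C@@H]4CO4)c(Br)c1
A6 | alternative 3 | [(2R,3R)-2-[4-(benzyloxy)-3-methoxyphenyl]-5-(dimethoxymethyl)-7-methoxy-2,3-dihydro-1-benzofuran-3-yl]methanol (identical with 8) | COC(OC)c3cc(OC)c4c(c3)[C@H](CO)[C@H](c3ccc(OCc5ccccc5)c(OC)c3)O4
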